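The numbers in the tables stem from a simulated flask from invented constants; the scatter is artificial.

Read the fall of D in the theta and delta runs from their third and first readings on, so that the slow start of each run stays out.

| setting | epsilon | theta | delta | zeta | Monday's | Sunday's | Wednesday's | Saturday's | Thursday's | Friday's |
|---|---|---|---|---|---|---|---|---|---|---|
| D | 0.25 M | 0.25 M | 0.25 M | 0.22 M | 0.060 M | 0.25 M | 0.80 M | 0.12 M | 0.25 M | 0.15 M |
| L | 0.061 M | 0.30 M | 0.97 M | 0.263 M | 0.400 M | 0.0800 M | 0.0800 M | 0.200 M | 0.263 M | 1.00 M |
| remark | run made earlier | run made earlier | run made earlier | run made earlier |  |  |  |  |  |  |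
| time |  |  |  |  | 1.0 h | 1.0 h | 1.0 h | 1.0 h | 1.0 h | 1.0 h |
| volume of the second phase over the first |  |  |  |  | 2.0 | 2.0 | 2.0 | 2.0 | 2.0 | 2.0 |

| run | time / min | J / % | D / % |
|---|---|---|---|
| epsilon | 8.00 | 0.6 | 99.3 |
| epsilon | 15.0 | 3.1 | 97.5 |
| epsilon | 25.0 | 4.7 | 95.2 |
| epsilon | 30.0 | 6.4 | 95.3 |
| epsilon | 40.0 | 7.4 | 92.0 |
| theta | 3.00 | 2.1 | 99.3 |
| theta | 6.00 | 3.4 | 97.5 |
| theta | 12.0 | 10.2 | 91.1 |
| theta | 20.0 | 16.6 | 82.2 |
| theta | 40.0 | 28.8 | 65.8 |
| delta | 8.00 | 16.1 | 84.5 |
| delta | 15.0 | 34.1 | 64.7 |
| delta | 25.0 | 52.1 | 42.8 |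
| delta | 30.0 | 57.9 | 37.1 |
| delta | 40.0 | 65.9 | 25.9 |
| zeta | 8.00 | 3.8 | 96.2 |
| zeta | 15.0 | 10.6 | 89.5 |
| zeta | 25.0 | 18.6 | 80.4 |
| zeta | 30.0 | 22.3 | 76.3 |
| zeta | 40.0 | 27.5 | 69.5 |

(readings scatter by 0.5 percentage points)

- in the second phase: L; everything else is in the first
- charges count per volume of the first phase; a concentration in a rate is the amount of a species over the volume of its own phase; every rate counts per litre of the first phase
- the numbers in the tables scatter by 0.5 percentage points (one standard deviation)
- the earlier runs hold the two phases in the same ratio of volumes as the flask asked about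

- all flasks from highest to lowest amount of J, in percent of the D charged, at 1.0 h (Monday's / Sunday's / Wednesday's / Saturday's / Thursday's / Friday's)
- the amount of J, in percent of the D charged of the flask you put first, at 1.0 h
- the amount of J, in percent of the D charged of the flask you put last, at 1.0 h

Per unit of [L] charged, the slope of ln[D] is 6.46 × 10⁻⁴ M⁻¹ s⁻¹ in the theta run and 6.35 × 10⁻⁴ M⁻¹ s⁻¹ in the delta run, although [L] differs by a factor of 3.23. I call the delta value κ. At the last delta reading, J is 88.9% of the D lost.

Two chemists now dispute Wednesday's flask. The first freezes [L] at its charge (pseudo-first-order), so the share of D gone in the hour is one minus exp(−κ[L]t). That gives 16.7% in Wednesday's, the same as in Sunday's, and J near 14.8%.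

The second holds that each D takes one L, which the epsilon run does not test: by its last reading it had lost 8.00% of its D, against a ceiling of 24.4%. On that view, Wednesday's stops at [L]/[D], a ceiling of 10.0%, with J near 8.89%.

The frozen rate asks Wednesday's for 0.134 M of D against 0.0800 M of L charged, a quotient of 1.67. This demand ratio, the D turned over in the hour at frozen [L] over the L charged, tells which of the two numbers is the smaller: above one, the frozen share lies over the ceiling, so I treat L as the limiting reagent and take the ceiling. Friday's ratio is 0.135, so I use the frozen share there, with J near 79.9%. Taking the smaller of the two shares in each flask, I rank Friday's, Monday's, Thursday's, Saturday's, Sunday's, Wednesday's.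

For Wednesday's the forecast takes the second chemist's side, “L caps conversion at 10%”, and it gives Friday's > Monday's > Thursday's > Saturday's > Sunday's > Wednesday's, the same order as mine, with 73% and 7.2%, lower than my 79.9% and 8.89%.

The flask gives Friday's > Monday's > Thursday's > Saturday's > Sunday's > Wednesday's, with 74.4% at the top and 6.84% at the bottom.

    Q ⇌ L, rate k1*([Q] - [L]/K1) per volume of the first phase (partition coefficient = 0.360, kL = 0.00140 s⁻¹)
    D + Q → J (k = 0.00136 M⁻¹ s⁻¹)
    J → X (k = 1.29 × 10⁻⁶ s⁻¹)
    J ⇌ G (K = 0.460, k = 1.18 × 10⁻⁴ s⁻¹)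

Wednesday's lost 8.22% of its D, less than its ceiling and less than the frozen 16.7%, which sides with the second chemist; the first keeps Friday's, with 9.6% of D left against a frozen 10.2%. In Wednesday's, half the uptake of L as Q was done by 0.117 h, and half the loss of J to G by 0.614 h, later. A flask like Wednesday's with 0.32 M of D has a demand ratio of 0.668, below one, and lost 13.0% of its D, with 0.0212 M of Q standing and L at 21.4% of its own charge.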